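**Plan**

- Retrosynthesis: the propenoic acid C=C is cut back to the C5 aldehyde. Ring B (the dihydrofuran) is then opened at C3–C3a, and the CH2–O bond of the arm is cut in the same operation. Last, the O1–C2 ether bond is cut, leading to 5-iodovanillin and a cinnamyl carbonate made from syringaldehyde.
- Enabling feature (benzofuran numbering): C3 is attached to C3a of ring A (the fused benzene ring) and to an exocyclic CH2O carbon. This is the pattern left when an aryl radical at C3a closes on the inner carbon of a vinyl group held on O1–C2 and the outer carbon is then oxygenated.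
- Forward: ring C (the syringyl ring) is built up to an (E)-cinnamyl carbonate and joined to ring A through O1–C2. Ring B is closed by C3–C3a formation with nitroxide capture. The acrylic acid is then added, followed by N–O cleavage and desilylation.
- Stereochemistry: C2 (S) comes from an asymmetric allylic etherification under a chiral phosphoramidite. C3 (R) is relayed from C2 in the ring closure (trans). The E alkene comes from the decarboxylative condensation.

Key step: step 6

Assumption: the (Sa,Sc,Sc) ligand is taken to direct the phenoxide to the allyl face that gives the (S)-ether; if the sense of induction on this substrate is the reverse, the mirror-image ligand is used and nothing else changes.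

**Step 1**
Reactants: 1 syringaldehyde
Product: 2 4-[(tert-butyldimethylsilyl)oxy]-3,5-dimethoxybenzaldehyde
Conditions: TBSCl, imidazole, DMF, rt
Reagents that add atoms: tert-butyldimethylsilyl chloride, CC(C)(C)[Si](C)(C)Cl
Why: Imidazole-promoted silylation of the phenol masks the acidic para-hydroxyl, which would otherwise quench the ylide and hydride reagents and later permit quinone methide formation at the benzylic carbon.

**Step 2**
Reactants: 2 4-[(tert-butyldimethylsilyl)oxy]-3,5-dimethoxybenzaldehyde, 3 ethyl (triphenylphosphoranylidene)acetate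
Product: 4 ethyl (E)-3-{4-[(tert-butyldimethylsilyl)oxy]-3,5-dimethoxyphenyl}prop-2-enoate
Conditions: Ph3P=CHCO2Et, PhMe, 80 °C
Reagents that add atoms: ethyl (triphenylphosphoranylidene)acetate 3, CCOC(=O)C=P(c1ccccc1)(c1ccccc1)c1ccccc1
Why: Wittig olefination with a stabilised ylide runs under neutral conditions, should give the (E)-cinnamate and should leave the base-sensitive aryl silyl ether intact.

**Step 3**
Reactants: 4 ethyl (E)-3-{4-[(tert-butyldimethylsilyl)oxy]-3,5-dimethoxyphenyl}prop-2-enoate
Product: 5 (E)-3-{4-[(tert-butyldimethylsilyl)oxy]-3,5-dimethoxyphenyl}prop-2-en-1-ol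
Conditions: i-Bu2AlH, CH2Cl2, −78 °C
Reagents that add atoms: none
Why: 1,2-Reduction of an α,β-unsaturated ester with i-Bu2AlH at low temperature should stop at the allylic alcohol without touching the alkene or the silyl ether.

**Step 4**
Reactants: 5 (E)-3-{4-[(tert-butyldimethylsilyl)oxy]-3,5-dimethoxyphenyl}prop-2-en-1-ol
Product: 6 (E)-3-{4-[(tert-butyldimethylsilyl)oxy]-3,5-dimethoxyphenyl}prop-2-en-1-yl methyl carbonate
Conditions: ClCO2Me, pyridine, CH2Cl2, 0 °C
Reagents that add atoms: methyl chloroformate, COC(=O)Cl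
Why: Acylation of the primary allylic alcohol with a chloroformate gives the linear, achiral methyl carbonate, the usual electrophile for asymmetric allylic substitution, so no racemic branched electrophile is needed.

**Step 5**
Reactants: 6 (E)-3-{4-[(tert-butyldimethylsilyl)oxy]-3,5-dimethoxyphenyl}prop-2-en-1-yl methyl carbonate, 7 5-iodovanillin
Product: 9 4-{[(1S)-1-{4-[(tert-butyldimethylsilyl)oxy]-3,5-dimethoxyphenyl}prop-2-en-1-yl]oxy}-3-iodo-5-methoxybenzaldehyde, via sodium 4-formyl-2-iodo-6-methoxyphenolate 8 (not isolated)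
Conditions: 7, NaH, THF, 0 °C; then 6, [Ir(cod)Cl]2 (2 mol%), (Sa,Sc,Sc)-O,O'-(1,1'-binaphthalene-2,2'-diyl) N,N-bis(1-phenylethyl)phosphoramidite (4 mol%, pre-activated with n-PrNH2), THF, rt
Reagents that add atoms: none
Why: In this iridium-catalysed asymmetric allylic etherification the cyclometalated catalyst formed from [Ir(cod)Cl]2 and the phosphoramidite ionises the linear carbonate and the phenoxide attacks the aryl-bearing allyl terminus on the face opposite the metal, so the branched ether should form with C2 set as S by the ligand, while the iodide, the aldehyde and the silyl ether are spectators.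

**Step 6**
Reactants: 9 4-{[(1S)-1-{4-[(tert-butyldimethylsilyl)oxy]-3,5-dimethoxyphenyl}prop-2-en-1-yl]oxy}-3-iodo-5-methoxybenzaldehyde, 10 TEMPO
Product: 13 (2S,3R)-2-{4-[(tert-butyldimethylsilyl)oxy]-3,5-dimethoxyphenyl}-7-methoxy-3-{[(2,2,6,6-tetramethylpiperidin-1-yl)oxy]methyl}-2,3-dihydro-1-benzofuran-5-carbaldehyde, via C3a aryl radical 11 (not isolated), via cyclised primary radical 12 (not isolated)
Conditions: Bu3SnH (3 equiv, in portions), TEMPO (5 equiv), degassed PhMe, 70 °C
Reagents that add atoms: TEMPO 10, CC1(C)CCCC(C)(C)N1[O]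
Why: TEMPO takes hydrogen from Bu3SnH to give Bu3Sn•, which removes iodine from 9; the σ-aryl radical 11 at C3a attacks the inner vinyl carbon and the primary radical 12 couples at oxygen with a second TEMPO, so one operation makes C3–C3a and CH2–O. The closest known reaction type is the Bu3SnH-mediated cyclisation of ortho-halophenyl allyl ethers and N-allyl anilides with nitroxide capture of the cyclised radical. Ring B closes in the 5-exo-trig mode, the 6-endo mode being kinetically disfavoured for hexenyl-type aryl radicals, and fast nitroxide coupling should leave no time for neophyl-type ring expansion of 12 to a chroman. The new C3 centre is controlled by C2: in the chair-like transition state the C2 aryl group sits pseudo-equatorial and the alkene terminus turns away from it, so the CH2O arm should end trans to the aryl group (2S,3R), with any minor cis isomer removed by chromatography here. The step needs ring closure to outrun capture or reduction of 11, which the short O1–C2 tether secures because ortho-allyloxyaryl radicals cyclise far faster than they meet TEMPO or Bu3SnH at these concentrations. It also needs oxygen capture of 12 to outrun hydrogen transfer, which the excess of TEMPO over the slowly added Bu3SnH secures, while the aldehyde, silyl ether and benzylic ether are inert under these neutral conditions.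

**Step 7**
Reactants: 13 (2S,3R)-2-{4-[(tert-butyldimethylsilyl)oxy]-3,5-dimethoxyphenyl}-7-methoxy-3-{[(2,2,6,6-tetramethylpiperidin-1-yl)oxy]methyl}-2,3-dihydro-1-benzofuran-5-carbaldehyde, 14 malonic acid
Product: 16 (2E)-3-[(2S,3R)-2-{4-[(tert-butyldimethylsilyl)oxy]-3,5-dimethoxyphenyl}-7-methoxy-3-{[(2,2,6,6-tetramethylpiperidin-1-yl)oxy]methyl}-2,3-dihydro-1-benzofuran-5-yl]prop-2-enoic acid, via arylidenemalonic acid 15 (not isolated)
Conditions: CH2(CO2H)2, pyridine, piperidine (cat.), 80 °C
Reagents that add atoms: malonic acid 14, OC(=O)CC(=O)O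
Why: In this Knoevenagel–Doebner condensation the aryl aldehyde condenses with malonic acid under piperidine catalysis and diacid 15 loses CO2 in hot pyridine, which should give the (E)-cinnamic acid directly without affecting the alkoxyamine or either stereocentre.

**Step 8**
Reactants: 16 (2E)-3-[(2S,3R)-2-{4-[(tert-butyldimethylsilyl)oxy]-3,5-dimethoxyphenyl}-7-methoxy-3-{[(2,2,6,6-tetramethylpiperidin-1-yl)oxy]methyl}-2,3-dihydro-1-benzofuran-5-yl]prop-2-enoic acid
Product: 17 (2E)-3-[(2S,3R)-2-{4-[(tert-butyldimethylsilyl)oxy]-3,5-dimethoxyphenyl}-3-(hydroxymethyl)-7-methoxy-2,3-dihydro-1-benzofuran-5-yl]prop-2-enoic acid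
Conditions: Zn dust, AcOH/THF/H2O (3:1:1), 60 °C
Reagents that add atoms: none
Why: Reductive N–O cleavage of the alkoxyamine by zinc in acetic acid should free the primary alcohol, while the conjugated acid, the benzylic ether and the aryl silyl ether are not expected to be reduced.

**Step 9**
Reactants: 17 (2E)-3-[(2S,3R)-2-{4-[(tert-butyldimethylsilyl)oxy]-3,5-dimethoxyphenyl}-3-(hydroxymethyl)-7-methoxy-2,3-dihydro-1-benzofuran-5-yl]prop-2-enoic acid
Product: 18 (2E)-3-[(2S,3R)-2-(4-hydroxy-3,5-dimethoxyphenyl)-3-(hydroxymethyl)-7-methoxy-2,3-dihydro-1-benzofuran-5-yl]prop-2-enoic acid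
Conditions: Bu4NF, AcOH, THF, 0 °C to rt
Reagents that add atoms: none
Why: Fluoride-induced cleavage of the aryl silyl ether, buffered with acetic acid so that no free phenoxide can open ring B through a quinone methide, should release the target with both stereocentres untouched.

**Compound list**

1 | syringaldehyde (4-hydroxy-3,5-dimethoxybenzaldehyde) | COc1cc(C=O)cc(OC)c1O | starting material
2 | 4-[(tert-butyldimethylsilyl)oxy]-3,5-dimethoxybenzaldehyde | COc1cc(C=O)cc(OC)c1O[Si](C)(C)C(C)(C)C | intermediate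
3 | ethyl (triphenylphosphoranylidene)acetate | CCOC(=O)C=P(c1ccccc1)(c1ccccc1)c1ccccc1 | starting material
4 | ethyl (E)-3-{4-[(tert-butyldimethylsilyl)oxy]-3,5-dimethoxyphenyl}prop-2-enoate | CCOC(=O)/C=C/c1cc(OC)c(O[Si](C)(C)C(C)(C)C)c(OC)c1 | intermediate
5 | (E)-3-{4-[(tert-butyldimethylsilyl)oxy]-3,5-dimethoxyphenyl}prop-2-en-1-ol | OC/C=C/c1cc(OC)c(O[Si](C)(C)C(C)(C)C)c(OC)c1 | intermediate
6 | (E)-3-{4-[(tert-butyldimethylsilyl)oxy]-3,5-dimethoxyphenyl}prop-2-en-1-yl methyl carbonate | COC(=O)OC/C=C/c1cc(OC)c(O[Si](C)(C)C(C)(C)C)c(OC)c1 | intermediate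
7 | 5-iodovanillin (4-hydroxy-3-iodo-5-methoxybenzaldehyde) | COc1cc(C=O)cc(I)c1O | starting material
8 | sodium 4-formyl-2-iodo-6-methoxyphenolate | COc1cc(C=O)cc(I)c1[O-].[Na+] | intermediate
9 | 4-{[(1S)-1-{4-[(tert-butyldimethylsilyl)oxy]-3,5-dimethoxyphenyl}prop-2-en-1-yl]oxy}-3-iodo-5-methoxybenzaldehyde | COc1cc([C@H](C=C)Oc2c(OC)cc(C=O)cc2I)cc(OC)c1O[Si](C)(C)C(C)(C)C | intermediate
10 | TEMPO (2,2,6,6-tetramethylpiperidin-1-oxyl) | CC1(C)CCCC(C)(C)N1[O] | starting material
11 | 2-{[(1S)-1-{4-[(tert-butyldimethylsilyl)oxy]-3,5-dimethoxyphenyl}prop-2-en-1-yl]oxy}-5-formyl-3-methoxyphenyl radical (σ-radical at the carbon that bore iodine, the future C3a) | COc1cc([C@H](C=C)Oc2c(OC)cc(C=O)c[c]2)cc(OC)c1O[Si](C)(C)C(C)(C)C | intermediate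
12 | [(2S)-2-{4-[(tert-butyldimethylsilyl)oxy]-3,5-dimethoxyphenyl}-5-formyl-7-methoxy-2,3-dihydro-1-benzofuran-3-yl]methyl radical, CH2 arm trans to the C2 aryl group (C3 arranged as in 13) | COc1cc([C@H]2Oc3c(OC)cc(C=O)cc3[C@@H]2[CH2])cc(OC)c1O[Si](C)(C)C(C)(C)C | intermediate
13 | (2S,3R)-2-{4-[(tert-butyldimethylsilyl)oxy]-3,5-dimethoxyphenyl}-7-methoxy-3-{[(2,2,6,6-tetramethylpiperidin-1-yl)oxy]methyl}-2,3-dihydro-1-benzofuran-5-carbaldehyde | COc1cc([C@H]2Oc3c(OC)cc(C=O)cc3[C@@H]2CON2C(C)(C)CCCC2(C)C)cc(OC)c1O[Si](C)(C)C(C)(C)C | intermediate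
14 | malonic acid | OC(=O)CC(=O)O | starting material
15 | 2-{[(2S,3R)-2-{4-[(tert-butyldimethylsilyl)oxy]-3,5-dimethoxyphenyl}-7-methoxy-3-{[(2,2,6,6-tetramethylpiperidin-1-yl)oxy]methyl}-2,3-dihydro-1-benzofuran-5-yl]methylidene}propanedioic acid | COc1cc([C@H]2Oc3c(OC)cc(C=C(C(=O)O)C(=O)O)cc3[C@@H]2CON2C(C)(C)CCCC2(C)C)cc(OC)c1O[Si](C)(C)C(C)(C)C | intermediate
16 | (2E)-3-[(2S,3R)-2-{4-[(tert-butyldimethylsilyl)oxy]-3,5-dimethoxyphenyl}-7-methoxy-3-{[(2,2,6,6-tetramethylpiperidin-1-yl)oxy]methyl}-2,3-dihydro-1-benzofuran-5-yl]prop-2-enoic acid | COc1cc([C@H]2Oc3c(OC)cc(/C=C/C(=O)O)cc3[C@@H]2CON2C(C)(C)CCCC2(C)C)cc(OC)c1O[Si](C)(C)C(C)(C)C | intermediate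
17 | (2E)-3-[(2S,3R)-2-{4-[(tert-butyldimethylsilyl)oxy]-3,5-dimethoxyphenyl}-3-(hydroxymethyl)-7-methoxy-2,3-dihydro-1-benzofuran-5-yl]prop-2-enoic acid | COc1cc([C@H]2Oc3c(OC)cc(/C=C/C(=O)O)cc3[C@@H]2CO)cc(OC)c1O[Si](C)(C)C(C)(C)C | intermediate
18 | (2E)-3-[(2S,3R)-2-(4-hydroxy-3,5-dimethoxyphenyl)-3-(hydroxymethyl)-7-methoxy-2,3-dihydro-1-benzofuran-5-yl]prop-2-enoic acid | COc1cc([C@H]2Oc3c(OC)cc(/C=C/C(=O)O)cc3[C@@H]2CO)cc(OC)c1O | target

**Step count and risks**

Total step count: 9. Longest linear sequence: 9 steps (1 to 18); 7 enters at step 5.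

Steps most likely to fail:

1. Step 5. The hindered, electron-poor phenoxide may add too slowly to the allyl–iridium intermediate. The branched ether also carries a good leaving group on a benzylic allylic carbon and may be re-ionised by the catalyst, with drift to the linear ether and erosion of enantiopurity. The fallback leaves allyl–metal chemistry and forms O1–C2 by SN2 displacement, setting out from 2. Aldehyde 2 is treated with Zn(CH=CH2)2 (from CH2=CHMgBr and ZnCl2) and catalytic (+)-DAIB [(2R)-3-exo-(dimethylamino)isoborneol] in toluene at 0 °C. This should deliver vinyl to the Re face and give (R)-1-{4-[(tert-butyldimethylsilyl)oxy]-3,5-dimethoxyphenyl}prop-2-en-1-ol F1. Mitsunobu coupling of F1 with phenol 7 (PPh3, DIAD, toluene, −20 °C) should then invert the carbinol centre and bring the route back at 9.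

2. Step 6. Bu3SnH and TEMPO may consume each other faster than the radical sequence turns over, or hydrogen transfer to radical 12 may compete with nitroxide coupling; either leaves unreacted iodide or the 3-methyl compound. The fallback captures 12 with triplet oxygen instead and sets out from 9. Slow addition of Bu3SnH to 9 under a stream of dry air in toluene at 0 °C to rt should give, after the same 5-exo closure, (2S,3R)-2-{4-[(tert-butyldimethylsilyl)oxy]-3,5-dimethoxyphenyl}-3-(hydroperoxymethyl)-7-methoxy-2,3-dihydro-1-benzofuran-5-carbaldehyde F2. PPh3 added to the same flask should reduce it to (2S,3R)-2-{4-[(tert-butyldimethylsilyl)oxy]-3,5-dimethoxyphenyl}-3-(hydroxymethyl)-7-methoxy-2,3-dihydro-1-benzofuran-5-carbaldehyde F3. Knoevenagel–Doebner condensation of F3 with 14 (pyridine, cat. piperidine, 80 °C) should then pass through 2-{[(2S,3R)-2-{4-[(tert-butyldimethylsilyl)oxy]-3,5-dimethoxyphenyl}-3-(hydroxymethyl)-7-methoxy-2,3-dihydro-1-benzofuran-5-yl]methylidene}propanedioic acid F4 and come back to the route at 17, so the zinc step is no longer needed.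

3. Step 7. Hot pyridine and piperidine may strip the aryl silyl ether; the freed para-phenol can then open ring B through a quinone methide that the amine traps. Decarboxylation of 15 may also stall. The fallback builds the acrylate by phosphorus olefination under neutral conditions and sets out from 13. Heating 13 with allyl (triphenylphosphoranylidene)acetate in toluene at 60 °C should give allyl (2E)-3-[(2S,3R)-2-{4-[(tert-butyldimethylsilyl)oxy]-3,5-dimethoxyphenyl}-7-methoxy-3-{[(2,2,6,6-tetramethylpiperidin-1-yl)oxy]methyl}-2,3-dihydro-1-benzofuran-5-yl]prop-2-enoate F5. Pd(PPh3)4 with morpholine in THF at rt should then remove the allyl group and bring the route back at 16.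

**Further compounds**

F1 | step 5 | (R)-1-{4-[(tert-butyldimethylsilyl)oxy]-3,5-dimethoxyphenyl}prop-2-en-1-ol | COc1cc([C@@H](C=C)O)cc(OC)c1O[Si](C)(C)C(C)(C)C
F2 | step 6 | (2S,3R)-2-{4-[(tert-butyldimethylsilyl)oxy]-3,5-dimethoxyphenyl}-3-(hydroperoxymethyl)-7-methoxy-2,3-dihydro-1-benzofuran-5-carbaldehyde | COc1cc([C@H]2Oc3c(OC)cc(C=O)cc3[C@@H]2COO)cc(OC)c1O[Si](C)(C)C(C)(C)C
F3 | step 6 | (2S,3R)-2-{4-[(tert-butyldimethylsilyl)oxy]-3,5-dimethoxyphenyl}-3-(hydroxymethyl)-7-methoxy-2,3-dihydro-1-benzofuran-5-carbaldehyde | COc1cc([C@H]2Oc3c(OC)cc(C=O)cc3[C@@H]2CO)cc(OC)c1O[Si](C)(C)C(C)(C)C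
F4 | step 6 | 2-{[(2S,3R)-2-{4-[(tert-butyldimethylsilyl)oxy]-3,5-dimethoxyphenyl}-3-(hydroxymethyl)-7-methoxy-2,3-dihydro-1-benzofuran-5-yl]methylidene}propanedioic acid | COc1cc([C@H]2Oc3c(OC)cc(C=C(C(=O)O)C(=O)O)cc3[C@@H]2CO)cc(OC)c1O[Si](C)(C)C(C)(C)C
F5 | step 7 | allyl (2E)-3-[(2S,3R)-2-{4-[(tert-butyldimethylsilyl)oxy]-3,5-dimethoxyphenyl}-7-methoxy-3-{[(2,2,6,6-tetramethylpiperidin-1-yl)oxy]methyl}-2,3-dihydro-1-benzofuran-5-yl]prop-2-enoate | COc1cc([C@H]2Oc3c(OC)cc(/C=C/C(=O)OCC=C)cc3[C@@H]2CON2C(C)(C)CCCC2(C)C)cc(OC)c1O[Si](C)(C)C(C)(C)C
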